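**Retrosynthetic overview**

- The strategy rests on ring A'' of the flavone unit etherified at C8'' (atoms C4a''–C5''–C6''–C7''–C8''–C8a''): C5''–OH and C8''–O–aryl stand para to each other, and C7''–OMe lies between C6''–H and the ether carbon. A 4-aryloxy-3-methoxy-4-(4-oxopyran-2-yl)cyclobut-2-enone already holds these carbons and oxygens in that order.
- Last ring formed: ring A'', by cutting C5''–C4a'' in a retro electrocyclic ring expansion back to that cyclobutenone; the two benzyl ethers come off afterwards.
- The C8''–O–C4' ether is cut at O–C4' into the tertiary cyclobutenyl alkoxide and an aryl(2,4,6-trimethoxyphenyl)iodonium salt of ring B of the other flavone. A fluoride on that ring would not be displaced by so hindered an alkoxide below the temperature at which the four-membered ring opens.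
- The bond from the carbinol carbon to the pyranone is cut into a 6-lithiated 2-aryl-4-pyranone and 3-methoxycyclobutenedione, the latter from dimethyl squarate.
- Ring order: the 4-pyranone (later ring C'') and the chromone of the first unit (rings A and C) are made separately, the cyclobutenone joins them, and ring A'' closes last.

Key step: step 9

Remark: locants without primes and with one prime belong to the flavone whose ring B carries the ether oxygen at C4'; locants with two and three primes belong to the flavone etherified at C8''. The cyclobutenones with a quaternary carbon are racemic, and that centre disappears in step 9.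

**Route**

Step 1
Reactants: 1 dimethyl squarate
Product: 3 3-methoxycyclobut-3-ene-1,2-dione (methyl semisquarate), via carbinol 2 (not isolated)
Conditions: LiAlH(OtBu)3 (1.0 equiv), THF, −78 °C; H2O; then 12 M HCl (cat.), CH2Cl2, rt
Reagents that add atoms: none
Why: Low-temperature 1,2-reduction of one vinylogous ester carbonyl by the bulky alkoxyaluminium hydride should stop at racemic carbinol 2 (its stereocenter is lost again), and under acid the methoxy group at C2 expels the C4 hydroxyl through the double bond and the oxocarbenium ion is hydrolysed with loss of methanol, an acid-catalysed vinylogous hemiacetal collapse of the kind used to turn squarate adducts into alkoxycyclobutenediones.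

Step 2
Reactants: 4 (E)-4-methoxybut-3-en-2-one; 5 4-(benzyloxy)benzoyl chloride
Product: 7 2-[4-(benzyloxy)phenyl]-4H-pyran-4-one, via enol ether diketone 6 (not isolated)
Conditions: 4 (2 equiv), LiN(SiMe3)2 (2 equiv), THF, −78 °C; 5 (1 equiv); 1 M HCl work-up; then CF3CO2H, CH2Cl2, rt
Reagents that add atoms: none
Why: Claisen-type C-acylation of the kinetic lithium enolate of the vinylogous ester (the second equivalent of enolate takes up the acidic diketone proton) should give 6, whose enol oxygen adds 6-endo to the methoxyenone under acid and eliminates methanol, a standard γ-pyrone synthesis that leaves the aryl benzyl ether untouched.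

Step 3
Reactants: 7 2-[4-(benzyloxy)phenyl]-4H-pyran-4-one; 3 3-methoxycyclobut-3-ene-1,2-dione
Product: 9 racemic 4-{6-[4-(benzyloxy)phenyl]-4-oxo-4H-pyran-2-yl}-4-hydroxy-3-methoxycyclobut-2-en-1-one, via pyranyllithium 8 (not isolated)
Conditions: lithium 2,2,6,6-tetramethylpiperidide (1.05 equiv), THF, −78 °C, 10 min; cannulated into 3 (1.3 equiv), THF, −78 °C; aq NH4Cl, −78 °C
Reagents that add atoms: none
Why: The hindered, Lewis acid-free lithium amide should remove the most acidic ring proton, H6 next to the ring oxygen (the site at which chromones are metalated at C2 by amide bases), and vinyllithium 8 then adds 1,2 to the ketone-like carbonyl of 3 (the one beside the methoxy-bearing carbon, the other being deactivated as a vinylogous ester), as organolithium reagents do with 3-alkoxycyclobutenediones, so that the quaternary carbinol centre forms without control as a racemate that is later flattened to C8''.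

Step 4
Reactants: 10 2,4,6-trihydroxyacetophenone
Product: 11 1-(2,6-dihydroxy-4-methoxyphenyl)ethan-1-one
Conditions: Me2SO4 (1.0 equiv), K2CO3 (1.0 equiv), acetone, rt to 50 °C
Reagents that add atoms: dimethyl sulfate, COS(=O)(=O)OC
Why: Williamson methylation with one equivalent of reagent should go to the 4-hydroxyl, which is the most acidic (para to the acetyl group) and is not hydrogen-bonded to the carbonyl group.

Step 5
Reactants: 11 1-(2,6-dihydroxy-4-methoxyphenyl)ethan-1-one
Product: 12 1-[2-(benzyloxy)-6-hydroxy-4-methoxyphenyl]ethan-1-one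
Conditions: BnBr (1.05 equiv), K2CO3, acetone, reflux
Reagents that add atoms: benzyl bromide, BrCc1ccccc1
Why: Williamson benzylation should stop after one of the two equivalent hydroxyls has reacted, because the remaining one is locked in a hydrogen bond to the acetyl carbonyl and is a poor nucleophile.

Step 6
Reactants: 12 1-[2-(benzyloxy)-6-hydroxy-4-methoxyphenyl]ethan-1-one; 13 4-iodobenzoyl chloride
Product: 15 5-(benzyloxy)-2-(4-iodophenyl)-7-methoxy-4H-chromen-4-one, via diketone 14 (not isolated)
Conditions: LiN(SiMe3)2 (3.2 equiv), THF, −78 to −10 °C; 13, −78 °C to rt; 1 M HCl work-up; then TsOH·H2O (cat.), toluene, 80 °C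
Reagents that add atoms: none
Why: Baker–Venkataraman-type construction in which the phenoxide–enolate dianion of 12 is C-aroylated directly to 1,3-diketone 14 and mild acid then closes ring C by attack of the phenol on the enolised aryl ketone and loss of water, with catalytic sulfonic acid in toluene chosen to spare the peri benzyl ether.

Step 7
Reactants: 15 5-(benzyloxy)-2-(4-iodophenyl)-7-methoxy-4H-chromen-4-one
Product: 16 {4-[5-(benzyloxy)-7-methoxy-4-oxo-4H-chromen-2-yl]phenyl}(2,4,6-trimethoxyphenyl)iodonium 4-methylbenzenesulfonate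
Conditions: mCPBA (1.05 equiv), TsOH·H2O (1.05 equiv), MeCN–CH2Cl2, 40 °C; then 1,3,5-trimethoxybenzene (1.05 equiv), rt
Reagents that add atoms: 1,3,5-trimethoxybenzene, COc1cc(OC)cc(OC)c1; 4-methylbenzenesulfonic acid, Cc1ccc(S(=O)(=O)O)cc1
Why: Peracid oxidation of the aryl iodide in the presence of sulfonic acid should give the aryl(hydroxy)(tosyloxy) trivalent iodine species, which substitutes the very electron-rich 1,3,5-trimethoxybenzene electrophilically to the unsymmetrical diaryliodonium tosylate, a standard one-pot iodonium synthesis in which the protonated chromone keeps ring A from competing as the arene partner.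

Step 8
Reactants: 9 racemic 4-{6-[4-(benzyloxy)phenyl]-4-oxo-4H-pyran-2-yl}-4-hydroxy-3-methoxycyclobut-2-en-1-one; 16 {4-[5-(benzyloxy)-7-methoxy-4-oxo-4H-chromen-2-yl]phenyl}(2,4,6-trimethoxyphenyl)iodonium 4-methylbenzenesulfonate
Product: 17 racemic 4-{6-[4-(benzyloxy)phenyl]-4-oxo-4H-pyran-2-yl}-4-{4-[5-(benzyloxy)-7-methoxy-4-oxo-4H-chromen-2-yl]phenoxy}-3-methoxycyclobut-2-en-1-one
Conditions: NaN(SiMe3)2 (1.0 equiv), THF, −78 °C; then 16 (1.2 equiv), −78 to 0 °C
Reagents that add atoms: none
Why: Metal-free O-arylation of a tertiary alkoxide by a diaryliodonium salt, in which the alkoxide replaces tosylate on iodine and ligand coupling at the ipso carbon of the electron-poorer flavonyl ring forms the hindered ether below 0 °C while the electron-rich trimethoxyphenyl group leaves as the aryl iodide, so that no displacement on a weakly activated aryl fluoride is needed and the racemic stereocenter is not touched.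

Step 9
Reactants: 17 racemic 4-{6-[4-(benzyloxy)phenyl]-4-oxo-4H-pyran-2-yl}-4-{4-[5-(benzyloxy)-7-methoxy-4-oxo-4H-chromen-2-yl]phenoxy}-3-methoxycyclobut-2-en-1-one
Product: 20 5,4'''-di-O-benzyl ether of the target, via dienylketene 18 (not isolated), via dienone 19 (not isolated)
Conditions: dry degassed toluene (0.01 M), 110 °C, argon, sealed vessel
Reagents that add atoms: none
Why: On heating, the four-membered ring opens in a conrotatory four-electron process at the bond between its carbonyl carbon and the quaternary carbon, which gives dienylketene 18 with the ketene in conjugation with the new C(OMe)=C(OAr) bond and the C2=C3 bond of the pyranone. A disrotatory six-electron electrocyclisation then joins the electrophilic ketene carbon (the later C5'') to the nucleophilic C3 of the pyranone (the later C4a''), closing the six-membered carbocyclic ring A'' as dienone 19, and a proton shift from C4a'' to oxygen gives the phenol, held by a hydrogen bond to the C4'' carbonyl group. The closest known reaction type is the Moore-type thermal ring expansion of 4-alkenyl-, 4-aryl- and 4-heteroaryl-4-oxycyclobutenones to hydroquinone derivatives, of which this is the variant with an aryl ether instead of a hydroxyl, alkyl ether or silyl ether on the quaternary carbon. No stereocenter remains, since the quaternary centre of racemic 17 and the transient sp3 carbon C4a'' of 19 both become aromatic carbons. The selectivity that the step needs is torquoselectivity in the ring opening: the oxygen on the quaternary carbon, a lone-pair donor, should turn outward, which places the pyranyl group inward beside the ketene so that the intramolecular closure outruns dimerisation or capture of the ketene, helped by high dilution in dry, degassed solvent. The position of closure is unambiguous because only C3 of the pyranone completes a six-atom triene, and the substituents of ring A'' therefore come out as 5''-OH, 6''-H, 7''-OMe and 8''-OAr next to O1''.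

Step 10
Reactants: 20 5,4'''-di-O-benzyl ether of the target
Product: 21 5-hydroxy-2-(4-{[5-hydroxy-2-(4-hydroxyphenyl)-7-methoxy-4-oxo-4H-chromen-8-yl]oxy}phenyl)-7-methoxy-4H-chromen-4-one (target)
Conditions: H2 (1 atm), 10% Pd/C, THF–MeOH, rt
Reagents that add atoms: none
Why: Catalytic hydrogenolysis should cleave both benzylic C–O bonds under conditions that leave the diaryl ether, the methyl ethers and the chromone double bonds alone, which gives the target with its two chelated 5-hydroxyls and the free 4'''-hydroxyl.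

**Compound list**

1 | dimethyl squarate (3,4-dimethoxycyclobut-3-ene-1,2-dione) | COC1=C(OC)C(=O)C1=O | starting material
2 | racemic 4-hydroxy-2,3-dimethoxycyclobut-2-en-1-one | COC1=C(OC)C(O)C1=O | intermediate
3 | 3-methoxycyclobut-3-ene-1,2-dione | COC1=CC(=O)C1=O | intermediate
4 | (E)-4-methoxybut-3-en-2-one | CO/C=C/C(C)=O | starting material
5 | 4-(benzyloxy)benzoyl chloride | O=C(Cl)c1ccc(OCc2ccccc2)cc1 | starting material
6 | (E)-1-[4-(benzyloxy)phenyl]-5-methoxypent-4-ene-1,3-dione | CO/C=C/C(=O)CC(=O)c1ccc(OCc2ccccc2)cc1 | intermediate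
7 | 2-[4-(benzyloxy)phenyl]-4H-pyran-4-one | O=c1ccoc(-c2ccc(OCc3ccccc3)cc2)c1 | intermediate
8 | {6-[4-(benzyloxy)phenyl]-4-oxo-4H-pyran-2-yl}lithium | [Li]c1cc(=O)cc(-c2ccc(OCc3ccccc3)cc2)o1 | intermediate
9 | racemic 4-{6-[4-(benzyloxy)phenyl]-4-oxo-4H-pyran-2-yl}-4-hydroxy-3-methoxycyclobut-2-en-1-one | COC1=CC(=O)C1(O)c1cc(=O)cc(-c2ccc(OCc3ccccc3)cc2)o1 | intermediate
10 | 2,4,6-trihydroxyacetophenone | CC(=O)c1c(O)cc(O)cc1O | starting material
11 | 1-(2,6-dihydroxy-4-methoxyphenyl)ethan-1-one | CC(=O)c1c(O)cc(OC)cc1O | intermediate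
12 | 1-[2-(benzyloxy)-6-hydroxy-4-methoxyphenyl]ethan-1-one | CC(=O)c1c(O)cc(OC)cc1OCc1ccccc1 | intermediate
13 | 4-iodobenzoyl chloride | O=C(Cl)c1ccc(I)cc1 | starting material
14 | 1-[2-(benzyloxy)-6-hydroxy-4-methoxyphenyl]-3-(4-iodophenyl)propane-1,3-dione | O=C(CC(=O)c1ccc(I)cc1)c1c(O)cc(OC)cc1OCc1ccccc1 | intermediate
15 | 5-(benzyloxy)-2-(4-iodophenyl)-7-methoxy-4H-chromen-4-one | COc1cc(OCc2ccccc2)c2c(=O)cc(-c3ccc(I)cc3)oc2c1 | intermediate
16 | {4-[5-(benzyloxy)-7-methoxy-4-oxo-4H-chromen-2-yl]phenyl}(2,4,6-trimethoxyphenyl)iodonium 4-methylbenzenesulfonate | COc1cc(OCc2ccccc2)c2c(=O)cc(-c3ccc([I+]c4c(OC)cc(OC)cc4OC)cc3)oc2c1.Cc1ccc(S(=O)(=O)[O-])cc1 | intermediate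
17 | racemic 4-{6-[4-(benzyloxy)phenyl]-4-oxo-4H-pyran-2-yl}-4-{4-[5-(benzyloxy)-7-methoxy-4-oxo-4H-chromen-2-yl]phenoxy}-3-methoxycyclobut-2-en-1-one | COC1=CC(=O)C1(Oc1ccc(-c2cc(=O)c3c(OCc4ccccc4)cc(OC)cc3o2)cc1)c1cc(=O)cc(-c2ccc(OCc3ccccc3)cc2)o1 | intermediate
18 | (3Z)-4-{6-[4-(benzyloxy)phenyl]-4-oxo-4H-pyran-2-yl}-4-{4-[5-(benzyloxy)-7-methoxy-4-oxo-4H-chromen-2-yl]phenoxy}-3-methoxybuta-1,3-dien-1-one (dienylketene, pyranyl group cis to the ketene carbon chain) | O=C=C/C(OC)=C(/Oc1ccc(-c2cc(=O)c3c(OCc4ccccc4)cc(OC)cc3o2)cc1)c1cc(=O)cc(-c2ccc(OCc3ccccc3)cc2)o1 | intermediate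
19 | racemic 2-[4-(benzyloxy)phenyl]-8-{4-[5-(benzyloxy)-7-methoxy-4-oxo-4H-chromen-2-yl]phenoxy}-7-methoxy-4aH-chromene-4,5-dione | COC1=CC(=O)C2C(=O)C=C(c3ccc(OCc4ccccc4)cc3)OC2=C1Oc1ccc(-c2cc(=O)c3c(OCc4ccccc4)cc(OC)cc3o2)cc1 | intermediate
20 | 5-(benzyloxy)-2-[4-({2-[4-(benzyloxy)phenyl]-5-hydroxy-7-methoxy-4-oxo-4H-chromen-8-yl}oxy)phenyl]-7-methoxy-4H-chromen-4-one | COc1cc(OCc2ccccc2)c2c(=O)cc(-c3ccc(Oc4c(OC)cc(O)c5c(=O)cc(-c6ccc(OCc7ccccc7)cc6)oc45)cc3)oc2c1 | intermediate
21 | 5-hydroxy-2-(4-{[5-hydroxy-2-(4-hydroxyphenyl)-7-methoxy-4-oxo-4H-chromen-8-yl]oxy}phenyl)-7-methoxy-4H-chromen-4-one | COc1cc(O)c2c(=O)cc(-c3ccc(Oc4c(OC)cc(O)c5c(=O)cc(-c6ccc(O)cc6)oc45)cc3)oc2c1 | target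

**Step count and risks**

Total step count: 10. Longest linear sequence: 7 steps (steps 4, 5, 6, 7, 8, 9 and 10, from 2,4,6-trihydroxyacetophenone).

Steps most likely to fail:

1. Step 9. The ring opening may turn the aryloxy group inward, the ketene may be captured or oligomerise before it closes, or the pyranone double bond may be slow to give up its conjugation in the six-electron closure.
   Fallback (sets out from 11 and 5, comes back at 20): ring A'' is taken from an aromatic precursor and oxygenated instead of being built. Aroylation of the trianion of 11 with 5 (LiN(SiMe3)2, THF, −78 °C to rt) should give 1-[4-(benzyloxy)phenyl]-3-(2,6-dihydroxy-4-methoxyphenyl)propane-1,3-dione F1. Catalytic TsOH in toluene at 80 °C cyclises it to 2-[4-(benzyloxy)phenyl]-5-hydroxy-7-methoxy-4H-chromen-4-one F2. Elbs persulfate oxidation (K2S2O8, aqueous KOH, pyridine, rt) hydroxylates para to the 5-hydroxyl through potassium 2-[4-(benzyloxy)phenyl]-5-hydroxy-7-methoxy-4-oxo-4H-chromen-8-yl sulfate F3. Acid hydrolysis (dilute HCl, Na2SO3, 80 °C) then gives 2-[4-(benzyloxy)phenyl]-5,8-dihydroxy-7-methoxy-4H-chromen-4-one F4. The free, non-chelated 8-phenoxide of F4 is arylated with iodonium salt 16 (K2CO3, DMF, rt, argon) to give 20.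

2. Step 8. The sodium alkoxide may open to a butenolide or fragment before it is arylated, or the strong base may turn the iodonium salt into an aryne and so scramble the position of the ether.
   Fallback (sets out from 9, comes back at 20): the ether is made after the ring expansion, on a phenol. Silylation without a free alkoxide (tBuMe2SiOTf, 2,6-lutidine, CH2Cl2, −78 °C) should give racemic 4-{6-[4-(benzyloxy)phenyl]-4-oxo-4H-pyran-2-yl}-4-[(tert-butyldimethylsilyl)oxy]-3-methoxycyclobut-2-en-1-one F5. Thermolysis in toluene at 110 °C, the ring expansion in its established silyloxy form, gives 2-[4-(benzyloxy)phenyl]-8-[(tert-butyldimethylsilyl)oxy]-5-hydroxy-7-methoxy-4H-chromen-4-one F6. CsF in DMF in the presence of 16 then frees the 8-phenoxide and arylates it in the same flask to 20.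

3. Step 3. The pyranyllithium may add to pyranone that is not yet metalated, metalation may occur next to the carbonyl group instead of next to the ring oxygen, or the semisquarate may be deprotonated or attacked twice.
   Fallback (sets out from 7, comes back at 9): the nucleophile is made through a stable zinc species and a halide. Zincation of 7 with (2,2,6,6-tetramethylpiperidyl)ZnCl·LiCl (THF, 25 °C) should give {6-[4-(benzyloxy)phenyl]-4-oxo-4H-pyran-2-yl}zinc chloride F7. Iodolysis with I2 gives 2-[4-(benzyloxy)phenyl]-6-iodo-4H-pyran-4-one F8. Iodine–magnesium exchange (iPrMgCl·LiCl, THF, −78 °C) gives {6-[4-(benzyloxy)phenyl]-4-oxo-4H-pyran-2-yl}magnesium chloride F9, which is added to 3 at −78 °C and quenched with aqueous NH4Cl to give 9.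

**Further compounds**

F1 | step 9 | 1-[4-(benzyloxy)phenyl]-3-(2,6-dihydroxy-4-methoxyphenyl)propane-1,3-dione | O=C(CC(=O)c1ccc(OCc2ccccc2)cc1)c1c(O)cc(OC)cc1O
F2 | step 9 | 2-[4-(benzyloxy)phenyl]-5-hydroxy-7-methoxy-4H-chromen-4-one | COc1cc(O)c2c(=O)cc(-c3ccc(OCc4ccccc4)cc3)oc2c1
F3 | step 9 | potassium 2-[4-(benzyloxy)phenyl]-5-hydroxy-7-methoxy-4-oxo-4H-chromen-8-yl sulfate | COc1cc(O)c2c(=O)cc(-c3ccc(OCc4ccccc4)cc3)oc2c1OS(=O)(=O)[O-].[K+]
F4 | step 9 | 2-[4-(benzyloxy)phenyl]-5,8-dihydroxy-7-methoxy-4H-chromen-4-one | COc1cc(O)c2c(=O)cc(-c3ccc(OCc4ccccc4)cc3)oc2c1O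
F5 | step 8 | racemic 4-{6-[4-(benzyloxy)phenyl]-4-oxo-4H-pyran-2-yl}-4-[(tert-butyldimethylsilyl)oxy]-3-methoxycyclobut-2-en-1-one | COC1=CC(=O)C1(O[Si](C)(C)C(C)(C)C)c1cc(=O)cc(-c2ccc(OCc3ccccc3)cc2)o1
F6 | step 8 | 2-[4-(benzyloxy)phenyl]-8-[(tert-butyldimethylsilyl)oxy]-5-hydroxy-7-methoxy-4H-chromen-4-one | COc1cc(O)c2c(=O)cc(-c3ccc(OCc4ccccc4)cc3)oc2c1O[Si](C)(C)C(C)(C)C
F7 | step 3 | {6-[4-(benzyloxy)phenyl]-4-oxo-4H-pyran-2-yl}zinc chloride | Cl[Zn]c1cc(=O)cc(-c2ccc(OCc3ccccc3)cc2)o1
F8 | step 3 | 2-[4-(benzyloxy)phenyl]-6-iodo-4H-pyran-4-one | O=c1cc(I)oc(-c2ccc(OCc3ccccc3)cc2)c1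
F9 | step 3 | {6-[4-(benzyloxy)phenyl]-4-oxo-4H-pyran-2-yl}magnesium chloride | Cl[Mg]c1cc(=O)cc(-c2ccc(OCc3ccccc3)cc2)o1
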